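**Retrosynthetic overview**
1. Cut the C7–CH(CH3) bond. This gives decarboxycitrinin as the C7 nucleophile and the ethylidene o-quinone methide of the lactone half, released from a 1-sulfonylethyl precursor. Catalyst control sets the bridge carbon.
2. Both halves come from one lactone, (3R,4S)-6,8-dihydroxy-3,4,5-trimethylisochroman-1-one. Partial reduction and dehydration give the quinone methide half; acetaldehyde plus PhSO2H arms the other half.
3. Key disconnection: the benzo-fused δ-lactone comes from trans-(3R,4R)-3,4-dimethyl-β-lactone and the trianion of methyl 3,5-dioxoheptanoate. This is a four- to six-membered ring expansion that builds the benzene ring in the same operation.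
4. The β-lactone comes from cis-2,3-epoxybutane and CO, a three- to four-membered carbonylative ring expansion whose desymmetrisation sets C3/C4 of both halves. The diketo ester comes from methyl acetoacetate and N-methoxy-N-methylpropanamide.
5. Ring order: oxirane → oxetanone → benzene ring and δ-lactone together → pyran quinone methide (from the δ-lactone) → union of the two bicycles.

Assumption: the target is treated as the drawn 6-hydroxy-8-oxo tautomer, with descriptors 3R,4S in both halves and R at the bridge carbon, and the name is read as dicitrinone H.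

**Step 1**
Reactants: 1 cis-2,3-epoxybutane
Product: 2 (3R,4R)-3,4-dimethyloxetan-2-one
Conditions: [(salcy)Al(THF)2][Co(CO)4] (2 mol %, the enantiomer that delivers the (3R,4R)-lactone; salcy = dianion of N,N'-bis(3,5-di-tert-butylsalicylidene)-trans-cyclohexane-1,2-diamine), CO (60 bar), DME, 30 °C, 24 h; vacuum distillation
Reagents that add atoms: carbon monoxide, [C-]#[O+]
Why: Ring-expansion carbonylation of an epoxide by a Lewis acid/tetracarbonylcobaltate ion pair: the chiral aluminium cation binds the meso epoxide, Co(CO)4− opens the (S)-configured carbon with inversion, CO inserts with retention and the alkoxide closes on the acyl cobalt, so the cis epoxide gives only the trans lactone and the catalyst's choice between the enantiotopic carbons sets C3 and C4 of both halves (the ligand enantiomer is chosen by trial, and residual minor enantiomer is removed by recrystallising 10).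

**Step 2**
Reactants: 3 methyl acetoacetate; 4 N-methoxy-N-methylpropanamide
Product: 6 methyl 3,5-dioxoheptanoate, via acetoacetate dianion 5 (not isolated)
Conditions: NaH (1.1 equiv), THF, 0 °C; n-BuLi (1.05 equiv), 0 °C; 4 (0.9 equiv), 0 → 23 °C; 1 M HCl
Reagents that add atoms: none
Why: Weiler dianion γ-acylation (Claisen type): the γ-carbon of 5 is the most nucleophilic site and adds only once because the chelated Weinreb adduct survives until the acid quench; no stereocentre is formed.

**Step 3**
Reactants: 6 methyl 3,5-dioxoheptanoate; 2 (3R,4R)-3,4-dimethyloxetan-2-one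
Product: 10 (3R,4S)-6,8-dihydroxy-3,4,5-trimethylisochroman-1-one, via trilithium trianion 7 (not isolated), via open-chain triketo ester 8 (not isolated), via resorcylate ester 9 (not isolated)
Conditions: 6 (2.05 equiv), commercial iPr2NLi (LDA, 6.3 equiv), THF, −78 → 0 °C; 2 (1.0 equiv), −78 → −30 °C; AcOH quench, extraction; crude in MeOH, Cs2CO3 (3 equiv), 0 → 23 °C; then HCl/MeOH to pH 1, 40 °C
Reagents that add atoms: none
Why: Proposed new method: a benzannulative two-carbon ring expansion of a β-lactone, in which the terminal C6 carbanion of 7 (the hardest, most basic site) attacks the strained acyl carbon of 2 with acyl C–O scission (about 95 kJ/mol strain released, no external leaving group); the second equivalent of 7 then converts the product into its C5–C7 diketonate, which shields C8 from enolisation and the aldolate from retro-aldol cleavage; carbonate triggers the C2→C7 aldol, E1cB loss of water and tautomerisation to arene 9 (the C6 methyl blocks the competing Claisen mode, and the O9 hemiketal is reversible and drains to the arene); finally the hydroxyl freed from the old lactone closes on the ortho ester, so C8a and C1 end up inserted between the former acyl carbon and the ring oxygen with both stereocentres untouched (old C3 becomes C4, S only by a priority change; old C4 becomes C3, R); the closest known reaction types are terminal acylation of 1,3,5-tricarbonyl polyanions by esters followed by biomimetic aldol aromatisation, acyl opening of β-lactones by lithiated phosphonates or ester enolates, and side-chain-insertion ring expansion of lactones.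

**Step 4**
Reactants: 10 (3R,4S)-6,8-dihydroxy-3,4,5-trimethylisochroman-1-one
Product: 12 decarboxycitrinin (3R,4S)-6-hydroxy-3,4,5-trimethyl-3,4-dihydro-8H-isochromen-8-one, via lactol 11 (not isolated)
Conditions: iBu2AlH (DIBAL-H, 3.3 equiv), CH2Cl2, −78 °C, 2 h; 1 M HCl, −78 → 23 °C
Reagents that add atoms: none
Why: Partial lactone reduction: two equivalents are consumed by the phenols, the third adds once to the aluminium-chelated salicylate-type carbonyl to give an aluminate that is stable at −78 °C, and the 6,8-dihydroxyisochroman-1-ol 11 loses water on acid work-up to the quinone methide as citrinin-type lactols do; C3 and C4 are not touched.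

**Step 5**
Reactants: 10 (3R,4S)-6,8-dihydroxy-3,4,5-trimethylisochroman-1-one; 13 acetaldehyde
Product: 15 (3R,4S)-6,8-dihydroxy-3,4,5-trimethyl-7-[1-(phenylsulfonyl)ethyl]isochroman-1-one (both epimers at the sulfone carbon), via benzylic carbinol 14 (not isolated)
Conditions: CH3CHO (3 equiv), PhSO2H (1.5 equiv), HCO2H–H2O 2:1, 23 °C, sealed flask, 36 h
Reagents that add atoms: benzenesulfinic acid, O=S(O)c1ccccc1
Why: Three-component sulfinic acid condensation: C7, the only free ring position and activated by two ortho hydroxyls, is hydroxyalkylated, and the ionised carbinol is captured by excess soft sulfinate faster than by a second molecule of 10, giving a bench-stable o-quinone methide precursor; the new centre is a mixture, which is irrelevant because step 6 planarises it.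

**Step 6**
Reactants: 15 (3R,4S)-6,8-dihydroxy-3,4,5-trimethyl-7-[1-(phenylsulfonyl)ethyl]isochroman-1-one; 12 decarboxycitrinin
Product: 17 dicitrinone H (target), via ethylidene o-quinone methide 16 (not isolated)
Conditions: 12 (1.15 equiv), quinidine- or quinine-derived 9-epi squaramide 3-{[3,5-bis(trifluoromethyl)phenyl]amino}-4-[(6'-methoxycinchonan-9-yl)amino]cyclobut-3-ene-1,2-dione (10 mol %, one pseudoenantiomer, chosen to give the (R) bridge), 5% aq. NaHCO3, CH2Cl2–toluene 1:1, 0 °C, 24 h; 0.5 M HCl work-up
Reagents that add atoms: none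
Why: Organocatalytic conjugate addition of a cyclic 1,3-dicarbonyl-type C-nucleophile to an o-quinone methide released by E1cB loss of sulfinate from a 2-(1-sulfonylalkyl)phenol: the squaramide N–H bonds hold the carbonyl of 16, and the quinuclidinium-bound vinylogous carboxylate of 12 delivers C7 to the Re face of the ethylidene carbon, which sets the (R) bridge; the existing stereocentres are remote, so the catalyst decides, and the choice of pseudoenantiomer is the handle on the sense.

**Compound list**
1 | cis-2,3-epoxybutane (meso) | C[C@H]1O[C@H]1C | starting material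
2 | (3R,4R)-3,4-dimethyloxetan-2-one | O=C1O[C@H](C)[C@H]1C | intermediate
3 | methyl acetoacetate | COC(=O)CC(C)=O | starting material
4 | N-methoxy-N-methylpropanamide | CCC(=O)N(C)OC | starting material
5 | sodium lithium dianion of methyl acetoacetate | [Na+].[Li+].C=C([O-])C=C([O-])OC | intermediate
6 | methyl 3,5-dioxoheptanoate | CCC(=O)CC(=O)CC(=O)OC | intermediate
7 | trilithium trianion of methyl 3,5-dioxoheptanoate | [Li+].[Li+].[Li+].CC=C([O-])C=C([O-])C=C([O-])OC | intermediate
8 | methyl (8R,9R)-9-hydroxy-6,8-dimethyl-3,5,7-trioxodecanoate (C6 epimers) | O[C@H](C)[C@H](C(=O)C(C)C(=O)CC(=O)CC(=O)OC)C | intermediate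
9 | methyl 2,4-dihydroxy-6-[(2S,3R)-3-hydroxybutan-2-yl]-5-methylbenzoate | O[C@H](C)[C@H](c1c(C)c(O)cc(O)c1C(=O)OC)C | intermediate
10 | (3R,4S)-6,8-dihydroxy-3,4,5-trimethylisochroman-1-one | c1c(O)c(C)c2c(c1O)C(=O)O[C@H](C)[C@H]2C | intermediate
11 | (3R,4S)-3,4,5-trimethylisochromane-1,6,8-triol (C1 epimers) | c1c(O)c(C)c2c(c1O)C(O)O[C@H](C)[C@H]2C | intermediate
12 | decarboxycitrinin, (3R,4S)-6-hydroxy-3,4,5-trimethyl-3,4-dihydro-8H-isochromen-8-one | CC1=C2C(=CO[C@H](C)[C@H]2C)C(=O)C=C1O | intermediate
13 | acetaldehyde | CC=O | starting material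
14 | (3R,4S)-6,8-dihydroxy-7-(1-hydroxyethyl)-3,4,5-trimethylisochroman-1-one (carbinol epimers) | CC(O)c1c(O)c(C)c2c(c1O)C(=O)O[C@H](C)[C@H]2C | intermediate
15 | (3R,4S)-6,8-dihydroxy-3,4,5-trimethyl-7-[1-(phenylsulfonyl)ethyl]isochroman-1-one (sulfone-carbon epimers) | CC(c1c(O)c(C)c2c(c1O)C(=O)O[C@H](C)[C@H]2C)S(=O)(=O)c1ccccc1 | intermediate
16 | (3R,4S)-7-ethylidene-8-hydroxy-3,4,5-trimethyl-3,4-dihydro-1H-isochromene-1,6(7H)-dione | CC=C1C(=O)C(C)=C2C(=C1O)C(=O)O[C@H](C)[C@H]2C | intermediate
17 | dicitrinone H, (3R,4S)-7-{(1R)-1-[(3R,4S)-6-hydroxy-3,4,5-trimethyl-8-oxo-3,4-dihydro-8H-isochromen-7-yl]ethyl}-6,8-dihydroxy-3,4,5-trimethylisochroman-1-one | CC1=C2C(=CO[C@H](C)[C@H]2C)C(=O)C([C@H](C)c2c(O)c(C)c3c(c2O)C(=O)O[C@H](C)[C@H]3C)=C1O | target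

**Total step count:** 6. **Longest linear sequence:** 4 steps (1 → 2 → 10 → 12 → 17, or 3 → 6 → 10 → 15 → 17).

**Three steps most likely to fail**

Step 3 (the proposed new step).
- Risks: 2 may be enolised or β-eliminated by the polyanion. The chain may divert to a hemiketal or pyranone. The aldol onto the doubly α-branched C7 ketone may be slow. C8 may epimerise.
- Fallback: known chemistry that replaces the one-pot ring expansion by a protected, open-chain, stepwise sequence. It sets out from 2 (with 7 made from 6) and comes back at 10.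
- 2 is opened with Me(MeO)NH·HCl/AlMe3 to (2R,3R)-3-hydroxy-N-methoxy-N,2-dimethylbutanamide F1.
- F1 is silylated (TBSCl, imidazole) to (2R,3R)-3-(tert-butyldimethylsilyloxy)-N-methoxy-N,2-dimethylbutanamide F2.
- F2 acylates trianion 7 at its terminal carbon to give, after isolation, methyl (8R,9R)-9-(tert-butyldimethylsilyloxy)-6,8-dimethyl-3,5,7-trioxodecanoate F3. With the hydroxyl masked, no hemiketal can form.
- Carbonate-mediated biomimetic aromatisation (Cs2CO3, MeOH, then AcOH) gives methyl 6-[(2S,3R)-3-(tert-butyldimethylsilyloxy)butan-2-yl]-2,4-dihydroxy-5-methylbenzoate F4.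
- Aqueous HF in MeCN removes the silyl group to give 9, which lactonises to 10.

Step 6.
- Risks: 16 may tautomerise to the vinylphenol. Facial selectivity on a methyl-substituted o-quinone methide may be poor. 12 may self-condense.
- Fallback: make the bridge first and adjust the oxidation state last. It sets out from 15 and 10 and comes back at 17.
- 15 and 10 with K2CO3 in acetone give the bis-lactone 7,7'-(ethane-1,1-diyl)bis[(3R,4S)-6,8-dihydroxy-3,4,5-trimethylisochroman-1-one] F5. Its bridge carbon is not stereogenic because both aryl groups are identical.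
- iBu2AlH (5.2 equiv, −78 °C) reduces one of the two diastereotopic lactones to the mono-lactol F6.
- Acid work-up dehydrates F6 to 17 and its bridge epimer, (1S)-epi-dicitrinone H F7. These are separated by preparative HPLC, and unreacted F5 is recycled.

Step 5.
- Risks: C7 of the resorcylate lactone may be too weak a nucleophile for acetaldehyde, or double arylation to the ethylidene dimer may win.
- Fallback: acylation then reduction instead of hydroxyalkylation. It sets out from 10 and comes back at 15 by way of 14.
- Friedel–Crafts acetylation (Ac2O, BF3·OEt2, 70 °C) gives (3R,4S)-7-acetyl-6,8-dihydroxy-3,4,5-trimethylisochroman-1-one F8.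
- NaBH4 (THF–MeOH, 0 °C) gives carbinol 14, isolated this time.
- PhSO2H with catalytic TsOH in CH2Cl2 converts 14 into 15.

**Further compounds**
F1 | step 3 | (2R,3R)-3-hydroxy-N-methoxy-N,2-dimethylbutanamide | O[C@H](C)[C@H](C(=O)N(C)OC)C
F2 | step 3 | (2R,3R)-3-(tert-butyldimethylsilyloxy)-N-methoxy-N,2-dimethylbutanamide | CC(C)(C)[Si](C)(C)O[C@H](C)[C@H](C(=O)N(C)OC)C
F3 | step 3 | methyl (8R,9R)-9-(tert-butyldimethylsilyloxy)-6,8-dimethyl-3,5,7-trioxodecanoate | CC(C)(C)[Si](C)(C)O[C@H](C)[C@H](C(=O)C(C)C(=O)CC(=O)CC(=O)OC)C
F4 | step 3 | methyl 6-[(2S,3R)-3-(tert-butyldimethylsilyloxy)butan-2-yl]-2,4-dihydroxy-5-methylbenzoate | CC(C)(C)[Si](C)(C)O[C@H](C)[C@H](c1c(C)c(O)cc(O)c1C(=O)OC)C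
F5 | step 6 | 7,7'-(ethane-1,1-diyl)bis[(3R,4S)-6,8-dihydroxy-3,4,5-trimethylisochroman-1-one] | CC(c1c(O)c(C)c2c(c1O)C(=O)O[C@H](C)[C@H]2C)c1c(O)c(C)c2c(c1O)C(=O)O[C@H](C)[C@H]2C
F6 | step 6 | mono-lactol of the bis-lactone (epimers at C1 and at the bridge) | CC(c1c(O)c(C)c2c(c1O)C(O)O[C@H](C)[C@H]2C)c1c(O)c(C)c2c(c1O)C(=O)O[C@H](C)[C@H]2C
F7 | step 6 | (1S)-epi-dicitrinone H (bridge epimer of 17) | CC1=C2C(=CO[C@H](C)[C@H]2C)C(=O)C([C@@H](C)c2c(O)c(C)c3c(c2O)C(=O)O[C@H](C)[C@H]3C)=C1O
F8 | step 5 | (3R,4S)-7-acetyl-6,8-dihydroxy-3,4,5-trimethylisochroman-1-one | CC(=O)c1c(O)c(C)c2c(c1O)C(=O)O[C@H](C)[C@H]2C
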